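## Retrosynthetic overview

1. Gilluone B ⇐ NH3 condensation on an enolic triketone dimer. The dimer ⇐ inverse-electron-demand oxa-[4+2] cycloaddition (then hemiketal opening) between a ring-B exo-methylene enone (quinone methide) and the C=C(OH) enol of the ring-A ester; this makes the CH2 bridge and the all-carbon quaternary centre.
2. Quinone methide ⇐ the C-methyl group of the C-acyl triketone (TEMPO/Ag2O alkoxyamine, thermal loss of TEMPO–H). Ring-A ester and ring-B triketone ⇐ O- versus C-acylation of one common o-quinol core with (R)-2-methylbutanoic acid.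
3. Core ⇐ vinylogous Dieckmann closure of a 5-acyl-dioxolanone. Its quaternary carbinol centre ⇐ L-lactic acid through the pivaldehyde acetal (self-regeneration of the stereocentre), acylated with (E)-3-methoxypent-2-enoyl chloride.
4. Ring order: the six-membered carbocycle is closed once and becomes both ring A and ring B; the dihydropyran ring of the cycloadduct forms last and opens in the same flask.

Assumption: L-lactic acid and (R)-2-methylbutanoic acid are bought enantiopure; enolised polyketones are drawn as one tautomer and their CIP letters follow that drawing (the spatial arrangement at the carbinol carbon does not change after step 4).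

## Route

Step 1
Reactants: 1 (S)-lactic acid; 2 pivaldehyde
Product: 3 (2S,5S)-2-tert-butyl-5-methyl-1,3-dioxolan-4-one
Conditions: cat. TsOH·H2O, cat. H2SO4, pentane, reflux, Dean–Stark; recrystallise from pentane at −78 °C (cis ≥ 96:4)
Reagents that add atoms: none
Why: Acid-catalysed acetalisation (Seebach dioxolanone, self-regeneration of stereocentres): the lactate centre is untouched and steers the new acetal centre cis, the cis isomer being enriched by crystallisation.

Step 2
Reactants: 4 methyl 3-oxopentanoate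
Product: 5 methyl (2E)-3-methoxypent-2-enoate
Conditions: HC(OMe)3 (1.2 equiv), cat. H2SO4, MeOH, rt, 24 h; then distil
Reagents that add atoms: trimethyl orthoformate, COC(OC)OC
Why: Ketalisation with the orthoester followed by acid-catalysed loss of methanol (enol ether formation) gives the β-methoxy enoate, the E isomer with MeO anti to the ester being the thermodynamic one.

Step 3
Reactants: 5 methyl (2E)-3-methoxypent-2-enoate
Product: 6 (2E)-3-methoxypent-2-enoic acid
Conditions: KOH (2 equiv), MeOH/H2O, 60 °C; then 1 M HCl, 0 °C, to pH 3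
Reagents that add atoms: potassium hydroxide, [K+].[OH-]
Why: Saponification; the enol ether survives base and a brief cold acidification.

Step 4
Reactants: 6 (2E)-3-methoxypent-2-enoic acid; 3 (2S,5S)-2-tert-butyl-5-methyl-1,3-dioxolan-4-one
Product: 9 (2S,5R)-2-tert-butyl-5-[(2E)-3-methoxypent-2-enoyl]-5-methyl-1,3-dioxolan-4-one, via acid chloride 7 (not isolated), via lithium enolate 8 (not isolated)
Conditions: 6, (COCl)2, cat. DMF, CH2Cl2, 0 °C → rt, evaporate; 3, LDA, THF, −78 °C, 30 min; then 7, −78 °C, 1 h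
Reagents that add atoms: none
Why: Claisen-type C-acylation of the Seebach lithium enolate with the acid chloride made in situ; the electrophile enters anti to tert-butyl, so the quaternary centre (5R) is set with retention of the lactate configuration and has no α-H left to epimerise.

Step 5
Reactants: 9 (2S,5R)-2-tert-butyl-5-[(2E)-3-methoxypent-2-enoyl]-5-methyl-1,3-dioxolan-4-one
Product: 11 (6S)-5,6-dihydroxy-3-methoxy-4,6-dimethylcyclohexa-2,4-dien-1-one, via lithium dienolate 10 (not isolated)
Conditions: LiHMDS (2.2 equiv), THF, −78 → 0 °C; AcOH (2.2 equiv), −78 °C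
Reagents that add atoms: none
Why: Vinylogous Dieckmann (intramolecular Claisen) condensation: γ-deprotonation is the only one possible, the dienolate closes the six-membered ring on the activated acetal-ester carbonyl, the hemiacetal alkoxide ejects pivaldehyde, and the quaternary carbinol centre is not involved.

Step 6
Reactants: 11 (6S)-5,6-dihydroxy-3-methoxy-4,6-dimethylcyclohexa-2,4-dien-1-one; 12 (R)-2-methylbutanoic acid
Product: 15 (1S)-2-hydroxy-4-methoxy-1,3-dimethyl-6-oxocyclohexa-2,4-dien-1-yl (2R)-2-methylbutanoate, via acid chloride 13 (not isolated), via dilithium salt 14 (not isolated)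
Conditions: 12, (COCl)2, cat. DMF, CH2Cl2, 0 °C → rt, evaporate; 11, LiHMDS (2.05 equiv), THF, −78 °C; then 13 (1.05 equiv), −78 °C, 30 min; AcOH (1 equiv)
Reagents that add atoms: none
Why: Dianion O-acylation: the localised tertiary alkoxide is far more nucleophilic than the vinylogous carboxylate, any enol ester formed passes its acyl group to the neighbouring alkoxide (O→O acyl shift to the tertiary ester), and the acid chloride is consumed at −78 °C before ketene formation can erode its α-centre.

Step 7
Reactants: 11 (6S)-5,6-dihydroxy-3-methoxy-4,6-dimethylcyclohexa-2,4-dien-1-one; 12 (R)-2-methylbutanoic acid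
Product: 17 (6R)-5,6-dihydroxy-3-methoxy-2,6-dimethyl-4-[(2R)-2-methylbutanoyl]cyclohexa-2,4-dien-1-one, via enol ester 16 (not isolated)
Conditions: DCC (1.1 equiv), DMAP (1.2 equiv), CH2Cl2, 0 °C → rt, 16 h
Reagents that add atoms: none
Why: Steglich esterification of the acidic enol, then DMAP-mediated O→C acyl migration (Fries-type rearrangement) to the only H-bearing nucleophilic ring carbon (C2–H of 11), driven by the chelated β-triketone; no new stereocentre.

Step 8
Reactants: 17 (6R)-5,6-dihydroxy-3-methoxy-2,6-dimethyl-4-[(2R)-2-methylbutanoyl]cyclohexa-2,4-dien-1-one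
Product: 18 (6R)-6-hydroxy-3-methoxy-2,6-dimethyl-4-[(2R)-2-methylbutanoyl]-2-[(2,2,6,6-tetramethylpiperidin-1-yl)oxy]cyclohex-3-ene-1,5-dione (both C2 epimers)
Conditions: TEMPO (1.2 equiv), Ag2O (1.5 equiv), THF, rt, dark, 2 h; filter through Celite, use crude
Reagents that add atoms: TEMPO, CC1(C)CCCC(C)(C)N1[O]
Why: Ag(I) oxidises the enolate by one electron and TEMPO traps the delocalised radical at the methyl-bearing carbon (radical–nitroxide coupling); trapping at the acyl-bearing carbon is reversible and unproductive, and the new centre is lost again in step 9.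

Step 9
Reactants: 18 (6R)-6-hydroxy-3-methoxy-2,6-dimethyl-4-[(2R)-2-methylbutanoyl]-2-[(2,2,6,6-tetramethylpiperidin-1-yl)oxy]cyclohex-3-ene-1,5-dione; 15 (1S)-2-hydroxy-4-methoxy-1,3-dimethyl-6-oxocyclohexa-2,4-dien-1-yl (2R)-2-methylbutanoate
Product: 21 (1R,3R)-3-{[(5R)-4,5-dihydroxy-2-methoxy-5-methyl-3-[(2R)-2-methylbutanoyl]-6-oxocyclohexa-1,3-dien-1-yl]methyl}-4-methoxy-1,3-dimethyl-2,6-dioxocyclohex-4-en-1-yl (2R)-2-methylbutanoate, via quinone methide 19 (not isolated), via hemiketal cycloadduct 20 (not isolated)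
Conditions: 15 (2 equiv), PhMe (0.05 M), 90 °C, 6 h, argon
Reagents that add atoms: none
Why: Thermal elimination of TEMPO–H unmasks the exo-methylene enone (quinone methide), whose s-cis C=C–C=O unit undergoes an inverse-electron-demand oxa-Diels–Alder reaction with the more electron-rich, methyl-substituted C=C(OH) enol of 15 (regiochemistry as in geminal C-alkylation of C-methylphloroglucinols), anti to the pseudo-axial acyloxy group so that the new quaternary centre is R, after which the hemiketal collapses to the ketone.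

Step 10
Reactants: 21 (1R,3R)-3-{[(5R)-4,5-dihydroxy-2-methoxy-5-methyl-3-[(2R)-2-methylbutanoyl]-6-oxocyclohexa-1,3-dien-1-yl]methyl}-4-methoxy-1,3-dimethyl-2,6-dioxocyclohex-4-en-1-yl (2R)-2-methylbutanoate
Product: 22 gilluone B
Conditions: NH4OAc (10 equiv), MeOH, 40 °C, 12 h
Reagents that add atoms: ammonium acetate, CC(=O)[O-].[NH4+]
Why: Enaminone formation (condensation of ammonia with the vinylogous acid) at the ring enol carbon gives the N–H···O=C chelated β-enaminone, while ring A has no acidic enol and its hindered vinylogous ester and tertiary ester should not react with buffered ammonium acetate.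

## Compound list

1 | (S)-lactic acid | C[C@H](O)C(=O)O | starting material
2 | pivaldehyde | CC(C)(C)C=O | starting material
3 | (2S,5S)-2-tert-butyl-5-methyl-1,3-dioxolan-4-one | C[C@@H]1O[C@H](C(C)(C)C)OC1=O | intermediate
4 | methyl 3-oxopentanoate | CCC(=O)CC(=O)OC | starting material
5 | methyl (2E)-3-methoxypent-2-enoate | COC(=O)/C=C(/OC)CC | intermediate
6 | (2E)-3-methoxypent-2-enoic acid | OC(=O)/C=C(/OC)CC | intermediate
7 | (2E)-3-methoxypent-2-enoyl chloride | ClC(=O)/C=C(/OC)CC | intermediate
8 | lithium enolate of 3 (lithium (2S)-2-tert-butyl-5-methyl-1,3-dioxol-4-olate) | CC1=C([O-])O[C@@H](C(C)(C)C)O1.[Li+] | intermediate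
9 | (2S,5R)-2-tert-butyl-5-[(2E)-3-methoxypent-2-enoyl]-5-methyl-1,3-dioxolan-4-one | C[C@]1(C(=O)/C=C(/OC)CC)O[C@H](C(C)(C)C)OC1=O | intermediate
10 | lithium dienolate of 9 (γ-deprotonated) | C[C@]1(C([O-])=CC(OC)=CC)O[C@H](C(C)(C)C)OC1=O.[Li+] | intermediate
11 | (6S)-5,6-dihydroxy-3-methoxy-4,6-dimethylcyclohexa-2,4-dien-1-one (common core) | C[C@@]1(O)C(=O)C=C(OC)C(C)=C1O | intermediate
12 | (R)-2-methylbutanoic acid | CC[C@@H](C)C(=O)O | starting material
13 | (R)-2-methylbutanoyl chloride | CC[C@@H](C)C(Cl)=O | intermediate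
14 | dilithium salt of 11 (alkoxide and enolate) | C[C@@]1([O-])C(=O)C=C(OC)C(C)=C1[O-].[Li+].[Li+] | intermediate
15 | (1S)-2-hydroxy-4-methoxy-1,3-dimethyl-6-oxocyclohexa-2,4-dien-1-yl (2R)-2-methylbutanoate (ring-A ester) | CC[C@@H](C)C(=O)O[C@]1(C)C(=O)C=C(OC)C(C)=C1O | intermediate
16 | enol (2R)-2-methylbutanoate of 11 (acyl on the enol oxygen, tertiary OH free) | C[C@@]1(O)C(=O)C=C(OC)C(C)=C1OC(=O)[C@H](C)CC | intermediate
17 | (6R)-5,6-dihydroxy-3-methoxy-2,6-dimethyl-4-[(2R)-2-methylbutanoyl]cyclohexa-2,4-dien-1-one (ring-B triketone) | CC1=C(OC)C(C(=O)[C@H](C)CC)=C(O)[C@@](C)(O)C1=O | intermediate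
18 | (6R)-6-hydroxy-3-methoxy-2,6-dimethyl-4-[(2R)-2-methylbutanoyl]-2-[(2,2,6,6-tetramethylpiperidin-1-yl)oxy]cyclohex-3-ene-1,5-dione (both C2 epimers) | CC[C@@H](C)C(=O)C1=C(OC)C(C)(ON2C(C)(C)CCCC2(C)C)C(=O)[C@](C)(O)C1=O | intermediate
19 | 6-hydroxy-3-methoxy-6-methyl-4-[(2R)-2-methylbutanoyl]-2-methylidenecyclohex-3-ene-1,5-dione, carbinol carbon as in 17 (quinone methide) | CC[C@@H](C)C(=O)C1=C(OC)C(=C)C(=O)[C@](C)(O)C1=O | intermediate
20 | hemiketal cycloadduct: dihydropyran fused to both carbocycles, former ring-B ketone oxygen bonded to the former enol carbon of 15, bridge CH2 bonded to its methyl-bearing carbon, O and CH2 cis, both anti to the acyloxy group | CC[C@@H](C)C(=O)O[C@]1(C)C(=O)C=C(OC)[C@@]2(C)CC3=C(O[C@@]12O)[C@](C)(O)C(=O)C(C(=O)[C@H](C)CC)=C3OC | intermediate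
21 | (1R,3R)-3-{[(5R)-4,5-dihydroxy-2-methoxy-5-methyl-3-[(2R)-2-methylbutanoyl]-6-oxocyclohexa-1,3-dien-1-yl]methyl}-4-methoxy-1,3-dimethyl-2,6-dioxocyclohex-4-en-1-yl (2R)-2-methylbutanoate | CC[C@@H](C)C(=O)O[C@]1(C)C(=O)C=C(OC)[C@@](C)(CC2=C(OC)C(C(=O)[C@H](C)CC)=C(O)[C@@](C)(O)C2=O)C1=O | intermediate
22 | gilluone B, (1R,3R)-3-{[(5R)-4-amino-5-hydroxy-2-methoxy-5-methyl-3-[(2R)-2-methylbutanoyl]-6-oxocyclohexa-1,3-dien-1-yl]methyl}-4-methoxy-1,3-dimethyl-2,6-dioxocyclohex-4-en-1-yl (2R)-2-methylbutanoate | CC[C@@H](C)C(=O)O[C@]1(C)C(=O)C=C(OC)[C@@](C)(CC2=C(OC)C(C(=O)[C@H](C)CC)=C(N)[C@@](C)(O)C2=O)C1=O | target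

## Summary

Total steps: 10. Longest linear sequence: 8 (steps 2, 3, 4, 5, 7, 8, 9, 10, from methyl 3-oxopentanoate).

Three steps most likely to fail:

**Step 8 (alkoxyamine formation on the C-methyl carbon).** The radical may be trapped at the wrong carbon, or the adduct may not lose TEMPO–H cleanly. The fallback rebuilds ring B with a leaving group already on the future bridge carbon. It sets out from 3 and comes back at 19 (and hence 21). Commercial methyl 5-methoxy-3-oxopentanoate is treated with trimethyl orthoformate and cat. H2SO4 to give methyl (2E)-3,5-dimethoxypent-2-enoate F1. This is saponified to (2E)-3,5-dimethoxypent-2-enoic acid F2 and activated with oxalyl chloride to (2E)-3,5-dimethoxypent-2-enoyl chloride F3. F3 acylates the lithium enolate 8 made from 3 to give (2S,5R)-2-tert-butyl-5-[(2E)-3,5-dimethoxypent-2-enoyl]-5-methyl-1,3-dioxolan-4-one F4. LiHMDS closes the ring to (6S)-5,6-dihydroxy-3-methoxy-4-(methoxymethyl)-6-methylcyclohexa-2,4-dien-1-one F5. DCC/DMAP C-acylation with 12 gives (6R)-5,6-dihydroxy-3-methoxy-2-(methoxymethyl)-6-methyl-4-[(2R)-2-methylbutanoyl]cyclohexa-2,4-dien-1-one F6. Heating F6 with 15 (PhMe, 100 °C, cat. PPTS) expels methanol by vinylogous β-elimination and gives the same quinone methide 19, which is trapped as in step 9.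

**Step 9 (regio- and face-selectivity of the cycloaddition).** The quinone methide may attack the unsubstituted vinylic carbon of 15 instead of the methyl-bearing one, and the facial preference is argued, not proven. The fallback blocks the competing carbon; it addresses the regiochemistry only. It sets out from 15 and comes back at 21. NBS (1.0 equiv, CH2Cl2, 0 °C) brominates the vinylic CH to give (1S)-5-bromo-2-hydroxy-4-methoxy-1,3-dimethyl-6-oxocyclohexa-2,4-dien-1-yl (2R)-2-methylbutanoate F7. F7 is heated with 18 as in step 9, where only the methyl-bearing enol carbon can react, giving the 5-bromo analogue of 21 F8. Hydrogenolysis of the vinylic C–Br bond (H2, Pd/C, NaOAc, EtOAc, rt) then returns 21.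

**Step 10 (chemo- and regioselective amination).** Ammonia could exchange a methoxy group or condense at the exocyclic acyl carbon. The fallback uses a more nucleophilic primary-amine surrogate under neutral conditions. It sets out from 21 and comes back at 22. 2,4-Dimethoxybenzylamine (1.1 equiv, CH2Cl2, 4 Å sieves, rt) condenses with the vinylogous acid to give the N-(2,4-dimethoxybenzyl) enaminone of 21 F9. TFA/Et3SiH (CH2Cl2, rt) removes the benzyl group to give 22.

## Further compounds

F1 | step 8 | methyl (2E)-3,5-dimethoxypent-2-enoate | COC(=O)/C=C(/OC)CCOC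
F2 | step 8 | (2E)-3,5-dimethoxypent-2-enoic acid | OC(=O)/C=C(/OC)CCOC
F3 | step 8 | (2E)-3,5-dimethoxypent-2-enoyl chloride | ClC(=O)/C=C(/OC)CCOC
F4 | step 8 | (2S,5R)-2-tert-butyl-5-[(2E)-3,5-dimethoxypent-2-enoyl]-5-methyl-1,3-dioxolan-4-one | C[C@]1(C(=O)/C=C(/OC)CCOC)O[C@H](C(C)(C)C)OC1=O
F5 | step 8 | (6S)-5,6-dihydroxy-3-methoxy-4-(methoxymethyl)-6-methylcyclohexa-2,4-dien-1-one | C[C@@]1(O)C(=O)C=C(OC)C(COC)=C1O
F6 | step 8 | (6R)-5,6-dihydroxy-3-methoxy-2-(methoxymethyl)-6-methyl-4-[(2R)-2-methylbutanoyl]cyclohexa-2,4-dien-1-one | COCC1=C(OC)C(C(=O)[C@H](C)CC)=C(O)[C@@](C)(O)C1=O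
F7 | step 9 | (1S)-5-bromo-2-hydroxy-4-methoxy-1,3-dimethyl-6-oxocyclohexa-2,4-dien-1-yl (2R)-2-methylbutanoate | CC[C@@H](C)C(=O)O[C@]1(C)C(=O)C(Br)=C(OC)C(C)=C1O
F8 | step 9 | 5-bromo analogue of 21 (Br on the vinylic carbon of the ring-A unit) | CC[C@@H](C)C(=O)O[C@]1(C)C(=O)C(Br)=C(OC)[C@@](C)(CC2=C(OC)C(C(=O)[C@H](C)CC)=C(O)[C@@](C)(O)C2=O)C1=O
F9 | step 10 | N-(2,4-dimethoxybenzyl) enaminone of 21 (N-benzylated gilluone B) | CC[C@@H](C)C(=O)O[C@]1(C)C(=O)C=C(OC)[C@@](C)(CC2=C(OC)C(C(=O)[C@H](C)CC)=C(NCc3ccc(OC)cc3OC)[C@@](C)(O)C2=O)C1=O
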